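**Retrosynthetic overview**
1. Ring A and ring B are bought intact as acetophenone 1 and aldehyde 2; only ring C (the pyranone) is built.
2. Last disconnection: both phenolic C–O bonds of ring B (C3'–O and C5'–O) go back to an aryl dibromide, so the two free hydroxyls are never confused with the three methyl ethers and no protecting group is needed.
3. The 5-OH comes from peri-selective O-demethylation of a 5,6,7-trimethoxy ring A, done before the C–O coupling.
4. Ring C: the O1–C2 bond closes by oxa-Michael addition on a chalcone made in the same flask from 1 and 2, followed by dehydrogenation.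
5. Order of ring formation: A and B pre-formed, C in step 1; forward order 1 + 2 → 5 → 7 → 9.

Assumption: the target has no stereocentre and no stable stereoaxis, so it is one achiral compound and no enantiocontrol is needed; 1 and 2 are taken as catalogue compounds.

**Step 1**
Reactants: 1 1-(6-hydroxy-2,3,4-trimethoxyphenyl)ethan-1-one; 2 3,5-dibromo-2-methoxybenzaldehyde
Product: 5 2-(3,5-dibromo-2-methoxyphenyl)-5,6,7-trimethoxy-4H-chromen-4-one, via chalcone 3 (not isolated), via flavanone 4 (not isolated)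
Conditions: pyrrolidine (0.5 equiv), I2 (10 mol%), DMSO, 80 → 140 °C
Reagents that add atoms: none
Why: Pyrrolidine condenses 1 with the electron-poor aldehyde 2 by enamine/iminium catalysis (Claisen–Schmidt condensation) to the E-chalcone, the ortho phenol closes ring C by 6-endo oxa-Michael addition (O1–C2 bond; the C2 centre of the flavanone is racemic and is erased at once), and iodine α-iodinates the flavanone and eliminates HI while DMSO re-oxidises HI to I2, which is the known amine/iodine/DMSO domino flavone synthesis and leaves the aryl bromides untouched.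

**Step 2**
Reactants: 5 2-(3,5-dibromo-2-methoxyphenyl)-5,6,7-trimethoxy-4H-chromen-4-one
Product: 7 2-(3,5-dibromo-2-methoxyphenyl)-5-hydroxy-6,7-dimethoxy-4H-chromen-4-one, via aryloxydichloroborane 6 (not isolated)
Conditions: BCl3 (1.3 equiv, 1 M in CH2Cl2), CH2Cl2, −20 → 0 °C; then H2O
Reagents that add atoms: none
Why: BCl3 sits in the six-membered chelate between the C4 carbonyl and the peri 5-methoxy oxygen, so chloride removes only that methyl group (chelation-controlled Lewis-acid ether cleavage), whereas the 6-, 7- and 2'-methoxy groups cannot chelate and survive near-stoichiometric BCl3 at low temperature, the C–Br bonds are inert, and water hydrolyses the boron chelate.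

**Step 3**
Reactants: 7 2-(3,5-dibromo-2-methoxyphenyl)-5-hydroxy-6,7-dimethoxy-4H-chromen-4-one
Product: 9 2-(3,5-dihydroxy-2-methoxyphenyl)-5-hydroxy-6,7-dimethoxy-4H-chromen-4-one, via bis(sulfonylethyl) ether 8 (not isolated)
Conditions: Pd2(dba)3 (2.5 mol%), tBuBrettPhos (6 mol%), MeSO2CH2CH2OH (3 equiv), Cs2CO3 (4 equiv), 1,4-dioxane, 90 °C; then KOtBu (5 equiv), THF, 0 → 25 °C; 1 M HCl quench
Reagents that add atoms: 2-(methylsulfonyl)ethanol, CS(=O)(=O)CCO
Why: Proposed new method: a twofold tandem palladium-catalysed C–O cross-coupling/E1cB unmasking in which 2-(methylsulfonyl)ethanol serves as a hydroxide surrogate, reasoning that zerovalent palladium carrying tBuBrettPhos inserts into each C–Br bond, the fairly acidic β-sulfonyl alcohol is deprotonated by Cs2CO3 (too weak to open the γ-pyrone) and exchanges onto divalent palladium, the bulky biaryl phosphine drives C–O reductive elimination ahead of β-hydride elimination, and KOtBu then removes the sulfone α-proton so that each aryl ether expels its phenoxide and methyl vinyl sulfone; the closest known reaction types are Buchwald–Hartwig-type etherification of aryl bromides with primary and fluorinated alcohols and the metal-free SNAr hydroxylation of activated aryl fluorides with the same alcohol, a combination that to my knowledge has not been described for unactivated aryl bromides, for a double coupling, or on a free 5-hydroxyflavone.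

**Compound list**
1 | 1-(6-hydroxy-2,3,4-trimethoxyphenyl)ethan-1-one | CC(=O)c1c(O)cc(OC)c(OC)c1OC | starting material
2 | 3,5-dibromo-2-methoxybenzaldehyde | COc1c(Br)cc(Br)cc1C=O | starting material
3 | (E)-3-(3,5-dibromo-2-methoxyphenyl)-1-(6-hydroxy-2,3,4-trimethoxyphenyl)prop-2-en-1-one | COc1cc(O)c(C(=O)/C=C/c2cc(Br)cc(Br)c2OC)c(OC)c1OC | intermediate
4 | (±)-2-(3,5-dibromo-2-methoxyphenyl)-5,6,7-trimethoxychroman-4-one (racemic) | COc1cc2OC(c3cc(Br)cc(Br)c3OC)CC(=O)c2c(OC)c1OC | intermediate
5 | 2-(3,5-dibromo-2-methoxyphenyl)-5,6,7-trimethoxy-4H-chromen-4-one | COc1cc2oc(-c3cc(Br)cc(Br)c3OC)cc(=O)c2c(OC)c1OC | intermediate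
6 | dichloro{[2-(3,5-dibromo-2-methoxyphenyl)-6,7-dimethoxy-4-oxo-4H-chromen-5-yl]oxy}borane | COc1cc2oc(-c3cc(Br)cc(Br)c3OC)cc(=O)c2c(OB(Cl)Cl)c1OC | intermediate
7 | 2-(3,5-dibromo-2-methoxyphenyl)-5-hydroxy-6,7-dimethoxy-4H-chromen-4-one | COc1cc2oc(-c3cc(Br)cc(Br)c3OC)cc(=O)c2c(O)c1OC | intermediate
8 | 5-hydroxy-6,7-dimethoxy-2-{2-methoxy-3,5-bis[2-(methylsulfonyl)ethoxy]phenyl}-4H-chromen-4-one | COc1cc2oc(-c3cc(OCCS(C)(=O)=O)cc(OCCS(C)(=O)=O)c3OC)cc(=O)c2c(O)c1OC | intermediate
9 | 2-(3,5-dihydroxy-2-methoxyphenyl)-5-hydroxy-6,7-dimethoxy-4H-chromen-4-one | COc1cc2oc(-c3cc(O)cc(O)c3OC)cc(=O)c2c(O)c1OC | target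

**Totals**
Total step count: 3. Longest linear sequence: 3 steps (1 or 2 → 5 → 7 → 9).

**Steps most likely to fail**

Step 3 (the proposed new step). Possible failures:
- β-hydride elimination from the palladium alkoxide, giving hydrodebromination.
- Sequestration of palladium by the chelating 5-phenoxide/carbonyl pair.
- A sluggish second coupling at the hindered C3'–Br.
- Incomplete E1cB release.

Fallback, known chemistry, setting out from 7 and coming back at 9: twofold Miyaura borylation of 7 (PdCl2(dppf) 5 mol%, B2pin2 2.6 equiv, KOAc 6 equiv, 1,4-dioxane, 90 °C) gives the bis(pinacol boronate) 5-hydroxy-6,7-dimethoxy-2-[2-methoxy-3,5-bis(4,4,5,5-tetramethyl-1,3,2-dioxaborolan-2-yl)phenyl]-4H-chromen-4-one F1. NaBO3·4H2O in THF/H2O at 25 °C then oxidises both C–B bonds (aryl shift from boron to oxygen) to give 9. This replaces the C–O coupling by C–B formation and oxidation and needs no strong base.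

Step 1. Possible failures:
- The di-ortho-substituted ketone 1 may condense slowly.
- Pyrrolidine may displace the methoxy group ortho to the formyl/iminium group of 2 if 2 is not consumed at 80 °C.
- Iodine may iodinate C8.

Fallback, setting out from 1 and coming back at 5 (Baker–Venkataraman approach): bought 3,5-dibromo-2-methoxybenzoic acid (COc1c(Br)cc(Br)cc1C(O)=O) is converted with (COCl)2 and catalytic DMF in CH2Cl2 into 3,5-dibromo-2-methoxybenzoyl chloride F2. Phenol 1 and F2 in pyridine at 25 °C give the ester 2-acetyl-3,4,5-trimethoxyphenyl 3,5-dibromo-2-methoxybenzoate F3. KOH in pyridine at 50 °C moves the aroyl group from oxygen to the acetyl carbon to give the diketone 1-(3,5-dibromo-2-methoxyphenyl)-3-(6-hydroxy-2,3,4-trimethoxyphenyl)propane-1,3-dione F4. Catalytic H2SO4 in AcOH at 100 °C closes ring C by cyclodehydration to 5.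

Step 2. Possible failure: over-demethylation at the crowded 6-methoxy group next to the boron chelate, or at the twisted 2'-methoxy group.

Fallback, setting out from 2 and coming back at 7 (the C5 oxygen is introduced by C–H oxygenation, not unmasked): 2 and bought 1-(2-hydroxy-4,5-dimethoxyphenyl)ethan-1-one (CC(=O)c1cc(OC)c(OC)cc1O) with KOH in EtOH at 25 °C give the chalcone (E)-3-(3,5-dibromo-2-methoxyphenyl)-1-(2-hydroxy-4,5-dimethoxyphenyl)prop-2-en-1-one F5. I2 (10 mol%) in DMSO at 130 °C cyclises and dehydrogenates it to the flavone 2-(3,5-dibromo-2-methoxyphenyl)-6,7-dimethoxy-4H-chromen-4-one F6. Ketone-directed ortho C–H oxygenation ([RuCl2(p-cymene)]2 5 mol%, PhI(OCOCF3)2 2 equiv, CF3CO2H/(CF3CO)2O, 80 °C) gives the ester 2-(3,5-dibromo-2-methoxyphenyl)-6,7-dimethoxy-4-oxo-4H-chromen-5-yl trifluoroacetate F7. Aqueous work-up hydrolyses F7 to 7.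

**Further compounds**
F1 | step 3 | 5-hydroxy-6,7-dimethoxy-2-[2-methoxy-3,5-bis(4,4,5,5-tetramethyl-1,3,2-dioxaborolan-2-yl)phenyl]-4H-chromen-4-one | COc1cc2oc(-c3cc(B4OC(C)(C)C(C)(C)O4)cc(B4OC(C)(C)C(C)(C)O4)c3OC)cc(=O)c2c(O)c1OC
F2 | step 1 | 3,5-dibromo-2-methoxybenzoyl chloride | COc1c(Br)cc(Br)cc1C(Cl)=O
F3 | step 1 | 2-acetyl-3,4,5-trimethoxyphenyl 3,5-dibromo-2-methoxybenzoate | COc1cc(OC(=O)c2cc(Br)cc(Br)c2OC)c(C(C)=O)c(OC)c1OC
F4 | step 1 | 1-(3,5-dibromo-2-methoxyphenyl)-3-(6-hydroxy-2,3,4-trimethoxyphenyl)propane-1,3-dione | COc1cc(O)c(C(=O)CC(=O)c2cc(Br)cc(Br)c2OC)c(OC)c1OC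
F5 | step 2 | (E)-3-(3,5-dibromo-2-methoxyphenyl)-1-(2-hydroxy-4,5-dimethoxyphenyl)prop-2-en-1-one | COc1cc(O)c(C(=O)/C=C/c2cc(Br)cc(Br)c2OC)cc1OC
F6 | step 2 | 2-(3,5-dibromo-2-methoxyphenyl)-6,7-dimethoxy-4H-chromen-4-one | COc1cc2oc(-c3cc(Br)cc(Br)c3OC)cc(=O)c2cc1OC
F7 | step 2 | 2-(3,5-dibromo-2-methoxyphenyl)-6,7-dimethoxy-4-oxo-4H-chromen-5-yl trifluoroacetate | COc1cc2oc(-c3cc(Br)cc(Br)c3OC)cc(=O)c2c(OC(=O)C(F)(F)F)c1OC
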